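Multiply the equivalents of L by the minutes first; I did, and the readings of Z fell on one curve.

| flask | J | L | E | remark | time |
|---|---|---|---|---|---|
| noon | 0.22 M | 1.5 equiv | 1 equiv | run made earlier |  |
| dawn | 0.22 M | 1.8 equiv | 1 equiv | run made earlier |  |
| midnight | 0.22 M | 2.2 equiv | 1 equiv | run made earlier |  |
| Friday's | 0.22 M | 1.20 equiv | 1.00 equiv |  | 15 min |
| Saturday's | 0.22 M | 2.00 equiv | 1.00 equiv |  | 15 min |
| Wednesday's | 0.22 M | 3.00 equiv | 1.00 equiv |  | 15 min |

| run | time / min | Z / % | Q / % |
|---|---|---|---|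
| noon | 0.833 | 3.4 | 0 |
| noon | 1.50 | 5.0 | 0.8 |
| noon | 3.00 | 7.1 | 0.4 |
| noon | 6.00 | 13.7 | 2.2 |
| noon | 10.0 | 17.0 | 4.5 |
| dawn | 0.833 | 2.2 | 1.5 |
| dawn | 1.50 | 5.5 | 0 |
| dawn | 3.00 | 11.0 | 0 |
| dawn | 6.00 | 15.0 | 2.4 |
| dawn | 10.0 | 17.8 | 4.6 |
| midnight | 1.00 | 6.0 | 1.7 |
| midnight | 2.50 | 10.9 | 0.1 |
| midnight | 5.00 | 15.2 | 2.7 |
| midnight | 8.00 | 20.0 | 2.8 |
| midnight | 10.0 | 21.1 | 7.2 |

(each reading ± 1 percentage point)

- Z at the end, in percent of the J charged, for each flask in turn (Friday's, Saturday's, Wednesday's)

- steps under discussion: J + L <-> E + Z; Z + L <-> E + Q; J <-> G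

Early Z grew with [L], so I took one early reading of Z from each run, at 1.50 min in the noon run, 1.50 min in the dawn run and 1.00 min in the midnight run, divided their sum by the sum of their equivalents × minutes, and multiplied by each flask's equivalents × minutes:

Friday's: θ = 0.415
Saturday's: θ = 0.692
Wednesday's: θ = 1.04
midnight run, last reading: θ = 0.508

This θ, the dose, is the turnover, counted in charges of J, that the early rate would have made; it is a pseudo-first-order exposure. One number looked enough: the dawn run at 3.00 min and the midnight run at 2.50 min share nearly one dose and read 11.0% and 10.9%. Friday's dose equals that of the dawn run's last reading, so I read 17.8% for Friday's. Beyond the readings I extended the midnight run, whose Z between 5.00 min and 10.0 min gave the exponent 0.473: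

Saturday's: Z = 24.4%
Wednesday's: Z = 29.6%

The forecast said 17%, 22% and 26%, below my figures, expecting that “Z flattens as Q drains it”.

The flasks gave 16.0%, 21.2% and 24.1%, so my curve ran high, by 5.5 percentage points on Wednesday's.

    J + L ⇌ E + Z (K = 1.40, k = 0.120 /M/min)
    Z + L ⇌ E + Q (K = 1.80, k = 0.110 /M/min)
    J ⇌ G (K = 1.10, k = 0.110 /min)

Wednesday's flask at 7.50 min had θ 0.520, below the 0.692 of Saturday's flask at its end, yet it held more Z, 22.9% against 21.2%, so minutes count apart from dose. J <-> G takes no L; G stood at 32.3% in Wednesday's flask then, against 37.4% in Saturday's. The passing of J into G, both ways, is the largest single effect proven on Saturday's Z : with the passing of J into G taken away, Saturday's flask reached 31.1% instead of 21.2%.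

The numbers in the tables come from a simulation on assumed constants; the scatter is artificial.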